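The earlier runs and the new flask are calculated for substances that don't exist, and the scatter is random.

A stall with substrate still standing is easily read as a dead catalyst, so I began by asking what the plateaus of the earlier runs follow.

| flask | substrate | partner | precatalyst | remark | time |
|---|---|---|---|---|---|
| zeta | 0.020 M | 0.014 M | 100 µM | run made earlier |  |
| theta | 0.020 M | 0.020 M | 100 µM | run made earlier |  |
| beta | 0.020 M | 0.031 M | 100 µM | run made earlier |  |
| gamma | 0.030 M | 0.014 M | 100 µM | run made earlier |  |
| teal | 0.020 M (fed, over 30 s) | 0.0140 M | 100 µM | all else is in the flask from the start; the feed brings no volume worth counting | 2.5 min |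
| green | 0.020 M (in portions, 4, over 30 s) | 0.0140 M | 100 µM | first portion at the start, last at 30 s | 2.5 min |
| blue | 0.020 M | 0.0140 M (fed, over 30 s) | 100 µM | all else is in the flask from the start; the feed brings no volume worth counting | 2.5 min |
| red | 0.020 M | 0.0140 M | 100 µM | everything together at the start | 2.5 min |

zeta run (percent of the substrate charged)

| time / s | target / % | substrate / % |
|---|---|---|
| 12.0 | 4.4 | 95.8 |
| 30.0 | 17.4 | 83.9 |
| 60.0 | 27.8 | 71.2 |
| 90.0 | 33.3 | 67.3 |

theta run (percent of the substrate charged)

| time / min | target / % | substrate / % |
|---|---|---|
| 0.833 | 31.8 | 68.9 |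
| 1.50 | 39.3 | 61.8 |
| 2.50 | 40.9 | 58.9 |
| 3.00 | 40.1 | 58.7 |

beta run (percent of the substrate charged)

| time / min | target / % | substrate / % |
|---|---|---|
| 0.417 | 20.8 | 79.5 |
| 1.00 | 41.2 | 58.7 |
| 2.00 | 46.6 | 53.1 |
| 3.00 | 47.0 | 52.8 |

gamma run (percent of the substrate charged)

| time / min | target / % | substrate / % |
|---|---|---|
| 0.833 | 18.1 | 82.4 |
| 1.50 | 21.8 | 77.7 |
| 2.50 | 23.0 | 76.7 |
| 3.00 | 23.8 | 77.2 |

(standard deviation of a reading: 0.5 percentage points)

1. the best flask by amount of target, in percent of the substrate charged; "all alike" if 1.5 percentage points covers them all (teal / green / blue / red / all alike)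
2. amount of target at the end, in percent of the substrate charged, teal
3. amount of target at the end, in percent of the substrate charged, green
4. amount of target at the end, in percent of the substrate charged, blue
5. amount of target at the end, in percent of the substrate charged, red

- the numbers in the tables scatter with a standard deviation of 0.5 percentage points

Raising substrate from 0.020 M in zeta to 0.030 M in gamma moved the last target reading from 0.00666 M to 0.00714 M, but raising partner to 0.031 M in beta gave 0.00940 M, so I took partner, which was never read, for the limiting reagent. Yet target did not keep step with the partner charge, so I divided the partner that missed the target by the partner that became target, called this the waste ratio, and divided it again by the charge. Zeta gave 78.7 M⁻¹, theta 74.7 M⁻¹ and beta 74.1 M⁻¹, and I froze this last reading as the waste coefficient.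

With everything in at the start, target is then the charge over one plus coefficient times charge, which put red at 34.4%, and I kept teal and green, which hold red's partner from the start, beside it. For blue I assumed that the feed stretch made the 0.00348 M of target that zeta had made by 30.0 s, and I gave that stretch the waste ratio of coefficient times peak partner level. That put my estimate of blue's peak partner level at 0.00836 M, and the rest of the run, reckoned as a flask charged with that level of partner, brought blue to 43.2%, so I committed to blue, higher than red.

The forecast differed: teal 35.5%, green 35.5%, blue 31.5%, red 36%, best red, holding that “Blue starves the catalyst of partner while its short life runs out”.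

Blue, at 46.1%, stood higher than teal at 33.4%, green at 33.6% and red at 34.4%.

    partner + free catalyst ⇌ catalyst intermediate A (K = 5700 M⁻¹, k = 500 M⁻¹ s⁻¹)
    substrate + catalyst intermediate A ⇌ catalyst intermediate B (K = 64.0 M⁻¹, k = 4500 M⁻¹ s⁻¹)
    catalyst intermediate B → free catalyst + target (k = 70.0 s⁻¹)
    2 partner → homo dimer (k = 1.50 M⁻¹ s⁻¹)
    precatalyst → free catalyst (k = 0.0360 s⁻¹)

In teal at 0.530 min partner entered catalyst intermediate A 2.7 times as fast, forward step alone, as it entered homo dimer, and blue averaged 0.00513 M of partner over its feed. Red's waste ratio was 1.03 and blue's 0.519, half of red's, and the coefficient 74.1 M⁻¹ reads blue's ratio as an all-at-start charge of 0.00700 M. A flask like teal with 0.0084 M of partner reckons by that coefficient to 25.9% and held 25.4%.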